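**Plan**
1. Numbering: the coumarin is benzo ring A fused to pyranone ring B (O1, C2=O, C3, C4–OH). The side chain runs from C1' (on C3) to C12' (CH2OBz), with methyls on C3', C7' and C11'.
2. Cuts, in retrosynthetic order: add an acetyl mask on O4, then cut C7'(sp2)–C8'(sp3), then C3–C1'. Next cut C7'–iodine, C7'–CH3 and C6'–C7' back to a C6' aldehyde. In the other half, cut O–benzoyl and C12'–O.
3. Enabling feature: C7' is the methyl-bearing sp2 carbon of the C6'=C7' alkene and can hold iodine trans to C5' as a configurationally stable alkenyl iodide. C8' is an unbranched primary CH2 whose radical meets only the C10'=C11' alkene two atoms away. Both carbons can therefore be electrophiles and are joined reductively. The only acidic site, O4–H of ring B, is silenced as its acetate.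
4. Forward order: geranyl acetate is cut to a C7 aldehyde and rebuilt to a C9 iodo-dienyl bromide. This is hung on C3 of bought 4-hydroxycoumarin (rings A and B are not built) and O-acetylated. It is then united with the C6 iodo-benzoate made from homoprenyl bromide, and the acetate is removed.
5. Stereochemistry: there is no stereocentre. 2'E comes from geranyl acetate. 6'E comes from syn-hydrozirconation, then retention in the iodinolysis and in the coupling. 10'E comes from the E-selective SeO2 oxidation.

Key step: step 11

Remark: geranyl acetate, 4-hydroxycoumarin and 5-bromo-2-methylpent-2-ene are taken as commercial. Stereocontrol here means the three E-alkenes only.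

**Step 1**
Reactants: 1 geranyl acetate
Product: 3 (E)-6-acetoxy-4-methylhex-4-enal, via ozonide 2 (not isolated)
Conditions: O3 (1.0 equiv, Sudan Red 7B end point), CH2Cl2, −78 °C; then PPh3 (1.1 equiv), −78 °C to rt
Reagents that add atoms: ozone, [O-][O+]=O
Why: Chemoselective ozonolysis (Criegee mechanism): electrophilic ozone should attack the electron-rich C6=C7 isopropylidene alkene well before the C2=C3 alkene, which is deactivated by the allylic acetoxy group, and PPh3 reduces the ozonide without touching the E-alkene.

**Step 2**
Reactants: 3 (E)-6-acetoxy-4-methylhex-4-enal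
Product: 5 (E)-3-methylhept-2-en-6-yn-1-ol, via enynyl acetate 4 (not isolated)
Conditions: dimethyl (1-diazo-2-oxopropyl)phosphonate (1.3 equiv), K2CO3 (2.5 equiv), MeOH, 0 °C to rt
Reagents that add atoms: dimethyl (1-diazo-2-oxopropyl)phosphonate, CC(=O)C(=[N+]=[N-])P(=O)(OC)OC
Why: Seyferth–Gilbert homologation in its Ohira–Bestmann form turns the enolisable aldehyde into the terminal alkyne under K2CO3/MeOH, and the same medium transesterifies the allylic acetate, so that deprotection costs no extra step.

**Step 3**
Reactants: 5 (E)-3-methylhept-2-en-6-yn-1-ol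
Product: 7 (E)-3-methyloct-2-en-6-yn-1-ol, via dilithio species 6 (not isolated)
Conditions: n-BuLi (2.1 equiv), THF, −78 to 0 °C; MeI (1.1 equiv), −78 °C to rt; H2O
Reagents that add atoms: methyl iodide, CI
Why: Acetylide alkylation: in the O,C-dilithio species the soft acetylide carbon should take up the single equivalent of MeI far faster than the aggregated lithium alkoxide, which places the future C7' methyl group.

**Step 4**
Reactants: 7 (E)-3-methyloct-2-en-6-yn-1-ol
Product: 9 (2E,6E)-7-iodo-3-methylocta-2,6-dien-1-ol, via alkenylzirconocene 8 (not isolated)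
Conditions: Cp2Zr(H)Cl (3 equiv), THF, rt then 45 °C, dark; I2 (2.5 equiv), THF, −20 °C; aq Na2S2O3
Reagents that add atoms: iodine, II
Why: Hydrozirconation–iodinolysis: after one equivalent of Cp2Zr(H)Cl is spent on the hydroxyl group, Zr–H adds syn to the alkyne, the excess reagent equilibrates zirconium to the less hindered methyl-bearing carbon C7, and iodine cleaves the C–Zr bond with retention, so that iodine ends trans to C5 (6E), the trisubstituted C2=C3 alkene being inert.

**Step 5**
Reactants: 9 (2E,6E)-7-iodo-3-methylocta-2,6-dien-1-ol
Product: 10 (2E,6E)-1-bromo-7-iodo-3-methylocta-2,6-diene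
Conditions: PBr3 (0.4 equiv), Et2O, 0 °C, dark
Reagents that add atoms: phosphorus tribromide, BrP(Br)Br
Why: SN2 bromination of a primary allylic alcohol with PBr3, as in the preparation of geranyl bromide, should proceed at 0 °C without allylic transposition or E/Z loss and leaves the alkenyl iodide alone.

**Step 6**
Reactants: 10 (2E,6E)-1-bromo-7-iodo-3-methylocta-2,6-diene; 11 4-hydroxycoumarin
Product: 12 4-hydroxy-3-[(2E,6E)-7-iodo-3-methylocta-2,6-dienyl]coumarin
Conditions: 11 (3 equiv), NaOH (3 equiv), H2O–THF 1:1, 0 °C to rt; then 1 M HCl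
Reagents that add atoms: none
Why: C-allylation of an ambident cyclic 1,3-dicarbonyl enolate: hydrogen bonding by water shields the hard enolate oxygen so that the soft primary allylic bromide should be attacked by C3 in an SN2 reaction that keeps the 2'E geometry, the excess of 11 holds back a second alkylation, and the acidic product is parted from neutral material by base extraction.

**Step 7**
Reactants: 12 4-hydroxy-3-[(2E,6E)-7-iodo-3-methylocta-2,6-dienyl]coumarin
Product: 13 4-acetoxy-3-[(2E,6E)-7-iodo-3-methylocta-2,6-dienyl]coumarin
Conditions: Ac2O (1.5 equiv), pyridine (3 equiv), CH2Cl2, 0 °C to rt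
Reagents that add atoms: acetic anhydride, CC(=O)OC(C)=O
Why: O-Acylation of the acidic enol (pyridine-mediated esterification) masks the only proton that could quench organonickel or organozinc species in step 11, C3 being blocked against C-acylation.

**Step 8**
Reactants: 14 5-bromo-2-methylpent-2-ene
Product: 15 (E)-5-bromo-2-methylpent-2-en-1-ol
Conditions: SeO2 (0.3 equiv), t-BuOOH (2.5 equiv, in decane), salicylic acid (0.1 equiv), CH2Cl2, 0 °C to rt
Reagents that add atoms: tert-butyl hydroperoxide, CC(C)(C)OO; selenium dioxide (oxygen carrier), O=[Se]=O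
Why: Riley-type SeO2 allylic oxidation: the ene reaction at the disubstituted alkene terminus followed by a [2,3]-sigmatropic shift with the chain held pseudo-equatorial should deliver oxygen only to the methyl group trans to the chain, which sets the E-allylic alcohol (future C10'=C11'), and the primary bromide is inert.

**Step 9**
Reactants: 15 (E)-5-bromo-2-methylpent-2-en-1-ol
Product: 16 (E)-5-bromo-2-methylpent-2-enyl benzoate
Conditions: BzCl (1.2 equiv), pyridine (2 equiv), DMAP (5 mol %), CH2Cl2, 0 °C
Reagents that add atoms: benzoyl chloride, O=C(Cl)c1ccccc1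
Why: DMAP-catalysed esterification of the primary allylic alcohol, in which the homoallylic bromide should not react with pyridine at 0 °C.

**Step 10**
Reactants: 16 (E)-5-bromo-2-methylpent-2-enyl benzoate
Product: 17 (E)-5-iodo-2-methylpent-2-enyl benzoate
Conditions: NaI (3 equiv), acetone, reflux, dark
Reagents that add atoms: sodium iodide, [Na+].[I-]
Why: Finkelstein reaction: SN2 exchange driven by precipitation of NaBr gives the iodide, whose ease of halogen-atom abstraction matches the reactivity of the alkenyl iodide partner, and the allylic benzoate is not displaced under these neutral conditions.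

**Step 11**
Reactants: 13 4-acetoxy-3-[(2E,6E)-7-iodo-3-methylocta-2,6-dienyl]coumarin; 17 (E)-5-iodo-2-methylpent-2-enyl benzoate
Product: 18 (2E,6E,10E)-12-(4-acetoxy-2-oxo-2H-chromen-3-yl)-2,6,10-trimethyldodeca-2,6,10-trienyl benzoate
Conditions: NiI2 (10 mol %), 4,4'-di-tert-butyl-2,2'-bipyridine (10 mol %), Zn dust (2.5 equiv), 17 (1.5 equiv), DMA, 23 °C, dark
Reagents that add atoms: none
Why: Zerovalent nickel carrying the bipyridine ligand inserts into the C7'(sp2)–iodine bond of 13 with retention of geometry, a monovalent nickel iodide abstracts iodine from 17 to release the primary C8' radical, the radical is captured by the divalent alkenylnickel species, and reductive elimination from trivalent nickel forms C7'–C8' while Zn returns the catalyst to its low-valent state. The closest known reaction type is the nickel-catalysed reductive cross-electrophile coupling of alkenyl halides with primary alkyl halides, in which two carbons of like (electrophilic) polarity are joined without a preformed organometal. No ring is closed and no stereocentre is formed; the 6'E geometry is controlled by the stereoretentive insertion and reductive elimination at the alkenyl iodide, in which iodine stands trans to C5'. Cross-coupling must win over homocoupling, which is secured by the two different activation modes (two-electron insertion for the sp2 iodide, halogen-atom abstraction for the sp3 iodide) and by the excess of 17. Chemoselectivity over the allylic benzoate, the enol acetate and the lactone of ring B rests on the much faster reaction of the two carbon–iodine bonds at room temperature, and the acetate removes the acidic O4–H that would protonate alkenylnickel or alkylzinc species. The C8' radical has only the C10'=C11' alkene two atoms away, so no five- or six-membered ring closure competes, and the nickel on C7' points away from the C2'=C3' alkene.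

**Step 12**
Reactants: 18 (2E,6E,10E)-12-(4-acetoxy-2-oxo-2H-chromen-3-yl)-2,6,10-trimethyldodeca-2,6,10-trienyl benzoate
Product: 19 E-omega-benzoyloxyferulenol
Conditions: NH4OAc (8 equiv), MeOH–H2O 4:1, rt
Reagents that add atoms: none
Why: Chemoselective solvolysis of an activated enol ester: the 4-acyloxycoumarin is a vinylogous mixed anhydride (its leaving group is as acidic as a carboxylic acid) and should be cleaved by neutral NH4OAc in aqueous methanol, conditions that spare alkyl benzoates and are too mild to cyclise the 4-OH onto the C2'=C3' alkene.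

**Compound list**
1 | geranyl acetate, (E)-3,7-dimethylocta-2,6-dienyl acetate | CC(C)=CCC/C(C)=C/COC(C)=O | starting material
2 | (E)-5-(5,5-dimethyl-1,2,4-trioxolan-3-yl)-3-methylpent-2-enyl acetate (racemic ozonide) | CC(=O)OC/C=C(\C)CCC1OOC(C)(C)O1 | intermediate
3 | (E)-6-acetoxy-4-methylhex-4-enal | O=CCC/C(C)=C/COC(C)=O | intermediate
4 | (E)-3-methylhept-2-en-6-ynyl acetate | C#CCC/C(C)=C/COC(C)=O | intermediate
5 | (E)-3-methylhept-2-en-6-yn-1-ol | C#CCC/C(C)=C/CO | intermediate
6 | O,C-dilithio derivative of 5 (lithium alkoxide and lithium acetylide) | [Li]C#CCC/C(C)=C/CO[Li] | intermediate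
7 | (E)-3-methyloct-2-en-6-yn-1-ol | CC#CCC/C(C)=C/CO | intermediate
8 | (2E,6E)-7-[chlorobis(cyclopentadienyl)zirconio]-3-methylocta-2,6-dienyl zirconocene chloride alkoxide (Cp drawn sigma-bound) | C/C(=C\CC/C(C)=C/CO[Zr](Cl)(C1C=CC=C1)C1C=CC=C1)[Zr](Cl)(C1C=CC=C1)C1C=CC=C1 | intermediate
9 | (2E,6E)-7-iodo-3-methylocta-2,6-dien-1-ol | C/C(I)=C\CC/C(C)=C/CO | intermediate
10 | (2E,6E)-1-bromo-7-iodo-3-methylocta-2,6-diene | C/C(I)=C\CC/C(C)=C/CBr | intermediate
11 | 4-hydroxycoumarin | O=c1cc(O)c2ccccc2o1 | starting material
12 | 4-hydroxy-3-[(2E,6E)-7-iodo-3-methylocta-2,6-dienyl]coumarin | C/C(I)=C\CC/C(C)=C/Cc1c(O)c2ccccc2oc1=O | intermediate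
13 | 4-acetoxy-3-[(2E,6E)-7-iodo-3-methylocta-2,6-dienyl]coumarin | C/C(I)=C\CC/C(C)=C/Cc1c(OC(C)=O)c2ccccc2oc1=O | intermediate
14 | 5-bromo-2-methylpent-2-ene (homoprenyl bromide) | CC(C)=CCCBr | starting material
15 | (E)-5-bromo-2-methylpent-2-en-1-ol | OC/C(C)=C/CCBr | intermediate
16 | (E)-5-bromo-2-methylpent-2-enyl benzoate | O=C(OC/C(C)=C/CCBr)c1ccccc1 | intermediate
17 | (E)-5-iodo-2-methylpent-2-enyl benzoate | O=C(OC/C(C)=C/CCI)c1ccccc1 | intermediate
18 | (2E,6E,10E)-12-(4-acetoxy-2-oxo-2H-chromen-3-yl)-2,6,10-trimethyldodeca-2,6,10-trienyl benzoate (O4-acetyl target) | C/C(=C\CC/C(C)=C/Cc1c(OC(C)=O)c2ccccc2oc1=O)CC/C=C(\C)COC(=O)c1ccccc1 | intermediate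
19 | E-omega-benzoyloxyferulenol, (2E,6E,10E)-12-(4-hydroxy-2-oxo-2H-chromen-3-yl)-2,6,10-trimethyldodeca-2,6,10-trienyl benzoate | C/C(=C\CC/C(C)=C/Cc1c(O)c2ccccc2oc1=O)CC/C=C(\C)COC(=O)c1ccccc1 | target

**Count**
Total steps: 12. Longest linear sequence: 9 (steps 1–7, 11, 12).

**Steps most likely to fail**

Step 11. Several processes may compete with the cross-coupling:
- homocoupling and hydrodehalogenation may outrun it;
- the 10'E geometry may leak through reversible three-membered ring closure of the homoallyl radical;
- low-valent nickel may insert into the allylic C12'–O bond.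

The fallback gives up the radical union for a polarity-differentiated two-electron coupling. It sets out from 17. Zinc insertion (Zn dust, LiCl, THF, rt) should give [(E)-5-(benzoyloxy)-4-methylpent-3-enyl]zinc iodide F1. Negishi coupling of this reagent with 13 under PdCl2(dppf) in THF at rt, with retention at the alkenyl iodide, comes back to the route at 18.

Step 4. Equilibration of zirconium to the methyl-bearing carbon may stay incomplete. Iodination would then occur partly at C6, and the regioisomers may be hard to part.

The fallback removes the regiochemical question by fixing C7' as a one-carbon extension of the aldehyde. It sets out from 3.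
- Ramirez olefination (CBr4, PPh3, CH2Cl2, 0 °C) should give (E)-7,7-dibromo-3-methylhepta-2,6-dienyl acetate F2.
- K2CO3 in MeOH gives (E)-7,7-dibromo-3-methylhepta-2,6-dien-1-ol F3.
- PBr3 in Et2O gives (E)-1,1,7-tribromo-5-methylhepta-1,5-diene F4.
- Alkylation of 11 under the conditions of step 6 gives 3-[(E)-7,7-dibromo-3-methylhepta-2,6-dienyl]-4-hydroxycoumarin F5.
- Ac2O and pyridine give 4-acetoxy-3-[(E)-7,7-dibromo-3-methylhepta-2,6-dienyl]coumarin F6.
- Negishi coupling with the organozinc iodide F1 under PdCl2(DPEphos) should engage only the bromine trans to C5'. This gives (2E,6Z,10E)-12-(4-acetoxy-2-oxo-2H-chromen-3-yl)-6-bromo-2,10-dimethyldodeca-2,6,10-trienyl benzoate F7.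
- Me2Zn with Pd(P(t-Bu)3)2 replaces the remaining bromine by methyl with retention, and the route is rejoined at 18.

Step 6. O-alkylation, a second alkylation at C3 and hydrolysis of the allylic bromide may all compete with the wanted C-allylation.

The fallback builds ring B around the chain instead of alkylating it. It sets out from 10.
- The dianion of 2'-hydroxyacetophenone (LiN(i-Pr)2, 2.2 equiv, THF, −78 to −10 °C) is alkylated at its methyl carbon. This gives (4E,8E)-1-(2-hydroxyphenyl)-9-iodo-5-methyldeca-4,8-dien-1-one F8.
- NaH and diethyl carbonate in THF at reflux, followed by dilute HCl, then close ring B. The closure runs by C-acylation of the ketone enolate and lactonisation through the phenoxide.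
- The route is rejoined at 12.

**Further compounds**
F1 | step 11 | [(E)-5-(benzoyloxy)-4-methylpent-3-enyl]zinc iodide | O=C(OC/C(C)=C/CC[Zn]I)c1ccccc1
F2 | step 4 | (E)-7,7-dibromo-3-methylhepta-2,6-dienyl acetate | CC(=O)OC/C=C(\C)CCC=C(Br)Br
F3 | step 4 | (E)-7,7-dibromo-3-methylhepta-2,6-dien-1-ol | OC/C=C(\C)CCC=C(Br)Br
F4 | step 4 | (E)-1,1,7-tribromo-5-methylhepta-1,5-diene | BrC/C=C(\C)CCC=C(Br)Br
F5 | step 4 | 3-[(E)-7,7-dibromo-3-methylhepta-2,6-dienyl]-4-hydroxycoumarin | O=c1oc2ccccc2c(O)c1C/C=C(\C)CCC=C(Br)Br
F6 | step 4 | 4-acetoxy-3-[(E)-7,7-dibromo-3-methylhepta-2,6-dienyl]coumarin | CC(=O)Oc1c(C/C=C(\C)CCC=C(Br)Br)c(=O)oc2ccccc12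
F7 | step 4 | (2E,6Z,10E)-12-(4-acetoxy-2-oxo-2H-chromen-3-yl)-6-bromo-2,10-dimethyldodeca-2,6,10-trienyl benzoate | Br/C(=C\CC/C(C)=C/Cc1c(OC(C)=O)c2ccccc2oc1=O)CC/C=C(\C)COC(=O)c1ccccc1
F8 | step 6 | (4E,8E)-1-(2-hydroxyphenyl)-9-iodo-5-methyldeca-4,8-dien-1-one | C/C(I)=C\CC/C(C)=C/CCC(=O)c1ccccc1O
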